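## Retrosynthetic overview

1. Target ⇒ bicyclo[3.3.1]nonane β-diketone with C1 benzoyl, C3 prenyl, C5 geranyl and an axial (endo) C7 prenyl group. One oxidative radical cascade forms the C3–CH bond (seven-membered ring), the cyclopentane C–C bond and the C–O bond.
2. That diketone ⇒ C3 prenylation and 1,4-hydrogenation of a 7-endo dienyl diketone.
3. Dienyl diketone ⇒ 3-chloro-5-geranyl-2,4,6-trihydroxybenzophenone, 2-(bromomethyl)-3-methylbut-2-enal and a methallyl phosphonate in one telescoped operation. Enantioselective alkylative dearomatization–annulation (C5–C6, C1–C8, C3–C10) gives a transient chloro hydroxy-adamantane that stores the endo C7 epimer; retro-aldol/olefination and dechlorination follow. The chlorine blocks C3.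
4. Building blocks ⇒ 2,4,6-trihydroxybenzophenone (chlorination, geranylation) and diethyl isopropylidenemalonate (reduction, oxidation, bromination).
5. Ring order: cyclohexanone ring of the bicyclo[3.3.1] core, with a temporary adamantane ring closed and reopened (step 6); seven-membered ring and cyclopentane together (step 9).

Atom labels used below: C1 benzoyl bridgehead, C2/C4/C9 carbonyl carbons, C3 between C2 and C4, C5 geranyl bridgehead, C6 CH2, C7 CH, C8 CMe2, C10 carbinol carbon of the adamantane (the aldehyde carbon after ring opening).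

Assumption: the cinchona catalyst in step 6 is the one that gives the C5 configuration drawn, and the enantiomeric purity it delivers is carried through; if it must be raised, the cage is isolated and recrystallised as in the fallback to step 6.

## Route

Step 1
Reactants: 1 diethyl 2-(propan-2-ylidene)propanedioate
Product: 2 2-(propan-2-ylidene)propane-1,3-diol
Conditions: i-Bu2AlH (4.5 equiv), CH2Cl2, −78 → 0 °C; aqueous work-up
Reagents that add atoms: none
Why: 1,2-reduction of both conjugated ester groups by i-Bu2AlH (ester-to-alcohol reduction) gives the symmetric allylic diol, and no stereocentre is formed.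

Step 2
Reactants: 2 2-(propan-2-ylidene)propane-1,3-diol
Product: 3 2-(hydroxymethyl)-3-methylbut-2-enal
Conditions: MnO2 (8 equiv), CH2Cl2, 23 °C
Reagents that add atoms: none
Why: MnO2 oxidises one primary allylic alcohol to the enal (selective allylic oxidation), and the second CH2OH, now on an electron-poor enal alkene, reacts much more slowly, so the mono-aldehyde is isolated; no stereocentre is formed.

Step 3
Reactants: 3 2-(hydroxymethyl)-3-methylbut-2-enal
Product: 4 2-(bromomethyl)-3-methylbut-2-enal
Conditions: CBr4, PPh3, CH2Cl2, 0 °C
Reagents that add atoms: carbon tetrabromide, BrC(Br)(Br)Br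
Why: the Appel reaction converts the primary allylic alcohol into the bromide under neutral conditions that leave the enal untouched; no stereocentre is formed.

Step 4
Reactants: 5 phenyl(2,4,6-trihydroxyphenyl)methanone
Product: 6 (3-chloro-2,4,6-trihydroxyphenyl)(phenyl)methanone
Conditions: N-chlorosuccinimide (1.0 equiv), MeCN, 0 °C
Reagents that add atoms: N-chlorosuccinimide, O=C1CCC(=O)N1Cl
Why: electrophilic aromatic substitution on the very electron-rich ring places chlorine on one of the two equivalent free carbons, and this chlorine (later C3) blocks that carbon so that later C-alkylation is directed to the other one; no stereocentre is formed.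

Step 5
Reactants: 6 (3-chloro-2,4,6-trihydroxyphenyl)(phenyl)methanone; 7 geranyl bromide
Product: 8 (3-chloro-5-geranyl-2,4,6-trihydroxyphenyl)(phenyl)methanone
Conditions: KOH (10% aq.), 0 °C
Reagents that add atoms: none
Why: C-alkylation of the phenoxide in water (allylation of a phloroglucinol) occurs at the only free ring carbon with retention of the E alkene; no stereocentre is formed.

Step 6
Reactants: 8 (3-chloro-5-geranyl-2,4,6-trihydroxyphenyl)(phenyl)methanone; 4 2-(bromomethyl)-3-methylbut-2-enal; 9 diethyl (2-methylprop-2-en-1-yl)phosphonate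
Product: 14 7-endo-dienyl diketone (1-benzoyl-5-geranyl-4-hydroxy-8,8-dimethyl-7-[(1E)-3-methylbuta-1,3-dienyl]bicyclo[3.3.1]non-3-ene-2,9-dione), via dearomatized enal 10 (not isolated), via bicyclic aldehyde 11 (not isolated), via chloro hydroxy-adamantane 12 (not isolated), via chloro diene 13 (not isolated)
Conditions: O-allyl-N-(9-anthracenylmethyl)cinchoninium or -cinchonidinium bromide (0.25 equiv, the pseudo-enantiomer that delivers (S)-10), CsOH·H2O (5 equiv), 4 Å MS, CH2Cl2, −50 °C; filter through Na2SO4, exchange solvent for THF; add to 9 (3 equiv)/KN(SiMe3)2 (4 equiv), THF, −78 → 0 °C; then AcOH, Zn dust, 0 → 23 °C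
Reagents that add atoms: none
Why: Proposed new method: the chiral ammonium phenoxide ion pair is C-alkylated at the geranyl-bearing carbon by SN2 attack on the allylic bromide from one face (catalytic enantioselective alkylative dearomatization, which sets C5; the chloro- and benzoyl-bearing carbons are far less nucleophilic), the C1 enolate then adds to the β,β-dimethyl enal (intramolecular Michael addition, C1 fixed by the bridge) and the C3 enolate adds to the aldehyde (aldol), so that cage 12 collects the material as the C7 epimer whose substituent faces C3, and when the crude cage alkoxide meets the phosphonate anion it reopens by retro-aldol cleavage of C3–C10 to the stabilised chloro-diketone enolate and the endo aldehyde 11, which is trapped before it can epimerise in an E-selective Horner–Wadsworth–Emmons olefination (closest known reaction type: retro-aldol opening of hydroxy-adamantane cores with in situ trapping of the aldehyde by an alkenyl cerium dichloride such as CH2=CHCeCl2), after which zinc in acetic acid reduces the α-chloro-β-diketone to the diketone without touching C1, C5 or C7.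

Step 7
Reactants: 14 7-endo-dienyl diketone
Product: 15 7-endo-prenyl diketone (1-benzoyl-5-geranyl-4-hydroxy-8,8-dimethyl-7-prenylbicyclo[3.3.1]non-3-ene-2,9-dione)
Conditions: Cr(CO)3(η6-naphthalene) (0.2 equiv), H2 (50 bar), THF, 45 °C
Reagents that add atoms: none
Why: the Cr(CO)3-arene catalyst adds H2 only across s-cis 1,3-dienes in a 1,4 sense (1,4-hydrogenation), turning the dienyl chain into the prenyl group while isolated alkenes, the ring-locked s-trans enone and the ketones stay intact; no stereocentre is formed.

Step 8
Reactants: 15 7-endo-prenyl diketone; 16 3-methylbut-2-en-1-yl acetate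
Product: 17 cascade precursor (1-benzoyl-5-geranyl-4-hydroxy-8,8-dimethyl-3-prenyl-7-endo-prenylbicyclo[3.3.1]non-3-ene-2,9-dione)
Conditions: Pd(PPh3)4 (0.05 equiv), Et3N (1.5 equiv), THF, 50 °C
Reagents that add atoms: none
Why: Tsuji–Trost allylation in which the soft diketone enolate attacks the (π-prenyl)Pd(PPh3)2 cation at its unsubstituted terminus to give the linear C3 prenyl group, and any O-prenyl enol ether re-ionises under zerovalent palladium and is funnelled to the C-alkylated product; no stereocentre is formed.

Step 9
Reactants: 17 cascade precursor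
Product: 19 target CNP0164095.2, via hydroperoxide 18 (not isolated)
Conditions: Mn(OAc)3·2H2O (0.3 equiv), AcOH, 5% O2 in N2 (1 atm), 23 °C; then PPh3 (1.5 equiv)
Reagents that add atoms: dioxygen, O=O
Why: Proposed new method: trivalent manganese oxidises the C2–C4 enol of 17 to the electrophilic C3 radical (closest known reaction type: Mn(OAc)3-mediated oxidative radical cyclisation and [3+2] annulation of 2-allyl-1,3-diketones, including its aerobic variant with catalytic metal), which cannot reach the equatorial bridgehead geranyl group and so adds to the CH terminus of the axial C7 prenyl group (7-exo-trig, closing the homoadamantane and fixing C3) with the tether twisted away from the C8 gem-dimethyl group so that the CMe2 end lies under C2 on the C1 side (sets the ring-fusion CH), the tertiary radical then closes the cyclopentane by 5-exo-trig attack on the C3 prenyl group through a chair-like transition state that places the new side chain trans to the CH2 bridge (sets the CH that bears the side chain), and the last tertiary radical, which has no alkene within reach, is trapped by O2 at low oxygen pressure and the hydroperoxide is reduced by PPh3.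

## Compound list

1 | diethyl 2-(propan-2-ylidene)propanedioate (diethyl isopropylidenemalonate) | CCOC(=O)C(=C(C)C)C(=O)OCC | starting material
2 | 2-(propan-2-ylidene)propane-1,3-diol | CC(C)=C(CO)CO | intermediate
3 | 2-(hydroxymethyl)-3-methylbut-2-enal | CC(C)=C(CO)C=O | intermediate
4 | 2-(bromomethyl)-3-methylbut-2-enal | CC(C)=C(CBr)C=O | intermediate
5 | phenyl(2,4,6-trihydroxyphenyl)methanone (2,4,6-trihydroxybenzophenone) | O=C(c1ccccc1)c1c(O)cc(O)cc1O | starting material
6 | (3-chloro-2,4,6-trihydroxyphenyl)(phenyl)methanone | O=C(c1ccccc1)c1c(O)c(Cl)c(O)cc1O | intermediate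
7 | geranyl bromide, (2E)-1-bromo-3,7-dimethylocta-2,6-diene | CC(C)=CCC/C(C)=C/CBr | starting material
8 | {3-chloro-5-[(2E)-3,7-dimethylocta-2,6-dien-1-yl]-2,4,6-trihydroxyphenyl}(phenyl)methanone | O=C(c1ccccc1)c1c(O)c(Cl)c(O)c(C/C=C(\C)CCC=C(C)C)c1O | intermediate
9 | diethyl (2-methylprop-2-en-1-yl)phosphonate | CCOP(=O)(CC(C)=C)OCC | starting material
10 | dearomatized enal, 2-[(3-benzoyl-5-chloro-1-geranyl-2,4-dihydroxy-6-oxocyclohexa-2,4-dien-1-yl)methyl]-3-methylbut-2-enal, C5 configured as in the SMILES | O=CC(=C(C)C)C[C@]1(C/C=C(\C)CCC=C(C)C)C(=O)C(Cl)=C(O)C(C(=O)c2ccccc2)=C1O | intermediate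
11 | bicyclic aldehyde, 1-benzoyl-3-chloro-5-geranyl-4-hydroxy-8,8-dimethyl-2,9-dioxobicyclo[3.3.1]non-3-ene-7-carbaldehyde, CHO endo (facing C3) | CC(C)=CCC/C(C)=C/C[C@@]12C[C@@H](C=O)C(C)(C)[C@](C(=O)c3ccccc3)(C2=O)C(=O)C(Cl)=C1O | intermediate
12 | chloro hydroxy-adamantane trione, 1-benzoyl-3-chloro-5-geranyl-10-hydroxy-8,8-dimethyladamantane-2,4,9-trione (C10 epimer drawn with OH away from C8; either epimer serves) | CC(C)=CCC/C(C)=C/C[C@@]12C[C@H]3[C@@H](O)[C@@](Cl)(C1=O)C(=O)[C@@](C(=O)c4ccccc4)(C2=O)C3(C)C | intermediate
13 | chloro diene, 1-benzoyl-3-chloro-5-geranyl-4-hydroxy-8,8-dimethyl-7-endo-[(1E)-3-methylbuta-1,3-dienyl]bicyclo[3.3.1]non-3-ene-2,9-dione | CC(C)=CCC/C(C)=C/C[C@@]12C[C@@H](/C=C/C(C)=C)C(C)(C)[C@](C(=O)c3ccccc3)(C2=O)C(=O)C(Cl)=C1O | intermediate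
14 | 7-endo-dienyl diketone, 1-benzoyl-5-geranyl-4-hydroxy-8,8-dimethyl-7-endo-[(1E)-3-methylbuta-1,3-dienyl]bicyclo[3.3.1]non-3-ene-2,9-dione | CC(C)=CCC/C(C)=C/C[C@@]12C[C@@H](/C=C/C(C)=C)C(C)(C)[C@](C(=O)c3ccccc3)(C2=O)C(=O)C=C1O | intermediate
15 | 7-endo-prenyl diketone, 1-benzoyl-5-geranyl-4-hydroxy-8,8-dimethyl-7-endo-prenylbicyclo[3.3.1]non-3-ene-2,9-dione | CC(C)=CCC/C(C)=C/C[C@@]12C[C@@H](CC=C(C)C)C(C)(C)[C@](C(=O)c3ccccc3)(C2=O)C(=O)C=C1O | intermediate
16 | 3-methylbut-2-en-1-yl acetate (prenyl acetate) | CC(C)=CCOC(C)=O | starting material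
17 | cascade precursor, 1-benzoyl-5-geranyl-4-hydroxy-8,8-dimethyl-3-prenyl-7-endo-prenylbicyclo[3.3.1]non-3-ene-2,9-dione | CC(C)=CCC/C(C)=C/C[C@@]12C[C@@H](CC=C(C)C)C(C)(C)[C@](C(=O)c3ccccc3)(C2=O)C(=O)C(CC=C(C)C)=C1O | intermediate
18 | hydroperoxide, the target with C(CH3)2OOH in place of C(CH3)2OH | CC(C)=CCC/C(C)=C/C[C@@]12C[C@H]3C[C@@H]4C(C)(C)[C@@H](C(C)(C)OO)C[C@]4(C1=O)C(=O)[C@@](C(=O)c1ccccc1)(C2=O)C3(C)C | intermediate
19 | CNP0164095.2, homoadamantane trione with C1 benzoyl, C5 geranyl, C8 gem-dimethyl and a C3-fused cyclopentane bearing gem-dimethyl and 2-hydroxypropan-2-yl | CC(C)=CCC/C(C)=C/C[C@@]12C[C@H]3C[C@@H]4C(C)(C)[C@@H](C(C)(C)O)C[C@]4(C1=O)C(=O)[C@@](C(=O)c1ccccc1)(C2=O)C3(C)C | target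

## Step count and risks

Total step count: 9. Longest linear sequence: 7 (steps 1, 2, 3, 6, 7, 8, 9; the branch from 5 is 6 steps).

Most likely to fail, first: step 9. Oxygen may intercept the first tertiary radical before the 5-exo closure, and the 7-exo addition may place the CMe2 end on the C5 side instead of the C1 side. The fallback sets out from 17 and removes oxygen from the cascade: Mn(OAc)3·2H2O (2.2 equiv) with Cu(OAc)2·H2O in degassed AcOH runs the same two cyclisations, and divalent copper oxidises the last radical to the alkene, giving the isopropenyl homoadamantane F1. Mukaiyama hydration of F1 (Co(acac)2 cat., PhSiH3, O2, i-PrOH, 0 °C), where the 1,1-disubstituted alkene reacts ahead of the trisubstituted geranyl alkenes, comes back to the route at 19. This fallback does not correct the facial selectivity of the 7-exo step.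

Second: step 6. The chloro substrate and this catalyst are untested in the cascade, and three things can go wrong:
- O-alkylation, or C-alkylation at the chloro-bearing carbon, may compete.
- The aldol may stall, because the chloro-diketone enolate is a weak aldol donor, so the cage may not hold the endo epimer.
- The telescoped olefination of the reopened cage may be slow.

The fallback sets out from 8 and splits the operation. Only the C-alkylation with 4 is run under the chiral ion pair (CsOH·H2O, toluene/CH2Cl2, −60 °C) and the dearomatized enal 10 is isolated. Both rings are then closed under acid (HCO2H, 23 °C): the C1 enol adds to the protonated enal and the C3 enol adds to the aldehyde. The cage is crystallised, which also raises its enantiomeric purity. It comes back at 12, which is then carried through the phosphonate and zinc stages of step 6 as a separate operation, and makes no compound outside the compound list (F0).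

Third: step 8. C3 of these diketones is flanked by two quaternary bridgeheads, so C-prenylation may stop at the O-prenyl ether. The fallback sets out from 15. O-allylation (allyl bromide, K2CO3, acetone) gives the allyl enol ether F2 (either enol oxygen serves). Claisen rearrangement (toluene, 110 °C) gives the C3-allyl diketone F3. Cross-metathesis with 2-methylbut-2-ene (second-generation Grubbs catalyst, CH2Cl2, 40 °C), in which the monosubstituted alkene reacts far faster than the trisubstituted ones, comes back at 17.

Further compounds

F1 | step 9 | isopropenyl homoadamantane, the target with C(CH3)=CH2 in place of C(CH3)2OH | CC(C)=CCC/C(C)=C/C[C@@]12C[C@H]3C[C@@H]4C(C)(C)[C@@H](C(C)=C)C[C@]4(C1=O)C(=O)[C@@](C(=O)c1ccccc1)(C2=O)C3(C)C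
F0 | step 6 | none | none
F2 | step 8 | allyl enol ether, 4-(allyloxy)-1-benzoyl-5-geranyl-8,8-dimethyl-7-endo-prenylbicyclo[3.3.1]non-3-ene-2,9-dione | CC(C)=CCC/C(C)=C/C[C@@]12C[C@@H](CC=C(C)C)C(C)(C)[C@](C(=O)c3ccccc3)(C2=O)C(=O)C=C1OCC=C
F3 | step 8 | C3-allyl diketone, 3-allyl-1-benzoyl-5-geranyl-4-hydroxy-8,8-dimethyl-7-endo-prenylbicyclo[3.3.1]non-3-ene-2,9-dione | CC(C)=CCC/C(C)=C/C[C@@]12C[C@@H](CC=C(C)C)C(C)(C)[C@](C(=O)c3ccccc3)(C2=O)C(=O)C(CC=C)=C1O
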